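(All constants are assumed, and the outcome is calculated.)

Take grey as the earlier run and green as its repeat with more D, and ask what the extra D buys.

| flask | G | D | time |
|---|---|---|---|
| grey | 20 mM | 18.0 mM | 25 s |
| green | 20 mM | 23.0 mM | 25 s |

    L + D → J + Z (k1 = 26.7 M⁻¹ s⁻¹)
    D + J ⇌ D.J, settled at all times (K2 = 8110 M⁻¹)
    G ⇌ L, rate k3*(cs3 - [L]) while solid is left; crystals form when [L] > cs3 (cs3 = 8.1 mM, k3 = 0.0895 s⁻¹)
    J → Q (k4 = 0.212 s⁻¹)
    Z → E (k5 = 3.32 × 10⁻⁵ s⁻¹)

- part of the G that has reacted (what has only dissolved counts as not reacted) at the end, grey
- part of the G that has reacted (what has only dissolved counts as not reacted) at the end, green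
- what raising the concentration of D from its lowest to its highest value here does to the part of the G that has reacted (what has only dissolved counts as not reacted) (changes below 5 percentage points count as none) (it rises / it falls / no change)

- G is a solid; its amount is given per volume of the solution
- at the start none of G is in solution
- what has only dissolved of G counts as not reacted
- run time (grey): 25 s

Count D for each G that reacts. Each L takes one D and gives one J. J then takes a second D: at the charged c_D in grey, the balance holds 150 J bound for each J free, so far more is bound than free. Two amounts therefore matter: half the charged c_D, 9.00 mM in grey, and the charged G, 20 mM. Call their ratio the reach of D, with D, at 0.900 per G charged in grey, as the limiting reagent counted twice: 45.0% for grey.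

Why no other amount? Reckoned at its starting rate throughout, dissolving delivers 18.1 mM over the run, more than half the charged c_D of green, 11.5 mM. Bound J at the charged c_D in grey drains with a half-life of 477 s, longer than the run. My reckoning for green is 57.5%, so the share should rise by 13 percentage points.

The forecast gives 46.5% for grey (43% to 50%) and 57% for green (52% to 61%), and its verdict is: it rises. Its grounds are that “each L consumed uses one D while the J it forms ties up a second D as D.J”. Its figures stand above mine for grey and below mine for green.

The flask gives 44.7% for grey and 53.5% for green: it rises, by 8.8 points, and this gap between the two flasks is due to the difference in c_D.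

Now test the second D directly. Remove the association in grey and the share reaches 59.7% instead of 44.7%, which is 27% of what is missing, so one part of it.

Use the reach on the neighbour of grey with 4.5 mM of D: it gives 11.3%. The run gives 14.4%.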